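**Retrosynthetic overview**

1. Target ⇒ C10–C11 disconnection: chelation-controlled addition of a non-8-enyl Grignard reagent to the oxolane-2-carbaldehyde that already carries the myristate (sets C10).
2. Aldehyde ⇒ ozonolysis of a styryl group; myristate ⇒ acylation of the ring hydroxyl, the only free OH at that stage.
3. The single ring (oxolane) ⇒ 5-exo SN2 closure of an anti-chlorohydrin/1,3-syn diol: the C9–OH displaces the C6 chloride with inversion.
4. Chlorodiol ⇒ one-pot boron aldol/syn-reduction (new for α-chloro aldehydes) of benzalacetone with (R)-2-chloroheptanal (C7–C8 bond; sets C7 and C9).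
5. (R)-2-Chloroheptanal ⇒ organocatalytic enantioselective α-chlorination of heptanal (first stereocentre, C6). Only one ring is formed, in step 3.

Assumption: the target is taken as drawn, (2S,3S,5R)-5-[(1R)-1-hydroxydec-9-en-1-yl]-2-pentyloxolan-3-yl tetradecanoate; chain locants C6/C7/C9/C10 = ring C2/ring C3/ring C5/side-chain carbinol; a one-pot sequence without isolation counts as one step.

**Route**

Step 1
Reactants: 1 heptanal
Product: 2 (R)-2-chloroheptanal
Conditions: (5R)-5-benzyl-2,2,3-trimethylimidazolidin-4-one·TFA (5 mol %), 2,3,4,5,6,6-hexachlorocyclohexa-2,4-dien-1-one (1.2 equiv), acetone, –30 °C; cold pentane trituration/filtration, used crude at once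
Reagents that add atoms: 2,3,4,5,6,6-hexachlorocyclohexa-2,4-dien-1-one, O=C1C(Cl)=C(Cl)C(Cl)=C(Cl)C1(Cl)Cl
Why: Enamine-mediated organocatalytic α-chlorination (MacMillan-type): the catalyst benzyl group shields one face of the E-enamine so chlorine is delivered to the other, and the (5R)-catalyst (antipode of the one that gives (S)-2-chloroalkanals) sets C6 as R (about 92 % ee expected), which becomes 6S after the inversion in step 3.

Step 2
Reactants: 2 (R)-2-chloroheptanal; 3 (E)-4-phenylbut-3-en-2-one
Product: 7 (1E,3R,5S,6R)-6-chloro-1-phenylundec-1-ene-3,5-diol, via boron dienolate 4 (not isolated), via boron aldolate 5 (not isolated), via lithium borate chelate 6 (not isolated)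
Conditions: 3 (1.3 equiv), c-Hex2BCl (1.4 equiv), Et3N (1.3 equiv), Et2O, –78→0 °C; then 2, –78 °C, 2 h; then LiBH4 (THF), –78 °C; then MeOH, pH 7 buffer, 30 % H2O2, 0 °C; chromatography
Reagents that add atoms: none
Why: Proposed new method: a Paterson-type one-pot dialkylboron aldol/LiBH4 reduction applied for the first time to an α-chloro aldehyde — dienolate 4 adds to 2 through a closed transition state with the C–Cl and C=O dipoles opposed (Cornforth/polar Felkin–Anh, 1,2-anti, giving 7S), and the six-membered boron chelate 5 is then reduced by external axial hydride in the 1,2-mode (Narasaka–Prasad-type 1,3-syn, giving 9R) before any epimerisable β-ketol is released; the closest known chemistry is the boron aldol–reduction with simple aldehydes and the anti-selective lithium-enolate aldol of α-chloro aldehydes.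

Step 3
Reactants: 7 (1E,3R,5S,6R)-6-chloro-1-phenylundec-1-ene-3,5-diol
Product: 8 (2S,3S,5R)-2-pentyl-5-[(E)-2-phenylethenyl]oxolan-3-ol
Conditions: AgOTf (1 equiv), Ag2O (1 equiv), THF, 20→40 °C, dark
Reagents that add atoms: none
Why: Silver-assisted intramolecular Williamson-type etherification (5-exo-tet SN2): only the C9 hydroxyl can reach C6 and displaces chloride with inversion (6R→6S) to give the 2,3-cis/2,5-trans oxolane, while Ag2O buffers TfOH so the cinnamyl carbinol is not ionised and no alkoxide is present to form an epoxide.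

Step 4
Reactants: 8 (2S,3S,5R)-2-pentyl-5-[(E)-2-phenylethenyl]oxolan-3-ol; 9 tetradecanoyl chloride
Product: 10 (2S,3S,5R)-2-pentyl-5-[(E)-2-phenylethenyl]oxolan-3-yl tetradecanoate
Conditions: pyridine, DMAP (cat.), CH2Cl2, 0 °C→rt
Reagents that add atoms: none
Why: DMAP-catalysed acylation with an acyl chloride of the single free hydroxyl; no stereocentre is involved and the allylic ether is inert.

Step 5
Reactants: 10 (2S,3S,5R)-2-pentyl-5-[(E)-2-phenylethenyl]oxolan-3-yl tetradecanoate
Product: 12 (2S,3S,5R)-5-formyl-2-pentyloxolan-3-yl tetradecanoate, via secondary ozonide 11 (not isolated)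
Conditions: O3, CH2Cl2, –78 °C; then PPh3, –78 °C→rt; short silica plug, used at once
Reagents that add atoms: ozone, [O-][O+]=O
Why: Ozonolysis (Criegee mechanism) of the only C=C with neutral reductive work-up gives the α-alkoxy aldehyde without epimerising ring C5 or touching the ester.

Step 6
Reactants: 12 (2S,3S,5R)-5-formyl-2-pentyloxolan-3-yl tetradecanoate; 13 9-bromonon-1-ene
Product: 16 (2S,3S,5R)-5-[(1R)-1-hydroxydec-9-en-1-yl]-2-pentyloxolan-3-yl tetradecanoate, via non-8-enylmagnesium bromide 14 (not isolated), via bromomagnesium alkoxide 15 (not isolated)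
Conditions: 13, Mg, Et2O, reflux; 12, MgBr2·OEt2 (2 equiv), CH2Cl2, –78 °C, then the Grignard solution (1.3 equiv), 1 h; aq NH4Cl
Reagents that add atoms: none
Why: Chelation-controlled (Cram-chelate) Grignard addition: magnesium bridges the aldehyde and ring oxygens and the alkyl group attacks from the side of the C5–H, opposite ring C4, giving the threo (10R) carbinol, while at –78 °C the aldehyde reacts far faster than the secondary myristate.

**Compound list**

1 | heptanal | CCCCCCC=O | starting material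
2 | (R)-2-chloroheptanal | CCCCC[C@@H](Cl)C=O | intermediate
3 | (E)-4-phenylbut-3-en-2-one | CC(=O)/C=C/c1ccccc1 | starting material
4 | dicyclohexyl{[(3E)-4-phenylbuta-1,3-dien-2-yl]oxy}borane | C=C(OB(C1CCCCC1)C2CCCCC2)/C=C/c3ccccc3 | intermediate
5 | (1E,5S,6R)-6-chloro-5-[(dicyclohexylboranyl)oxy]-1-phenylundec-1-en-3-one | CCCCC[C@@H](Cl)[C@@H](OB(C1CCCCC1)C2CCCCC2)CC(=O)/C=C/c3ccccc3 | intermediate
6 | lithium (4S,6R)-4-[(1R)-1-chlorohexyl]-2,2-dicyclohexyl-6-[(E)-2-phenylethenyl]-1,3,2-dioxaborinan-2-uide | [Li+].CCCCC[C@@H](Cl)[C@@H]1C[C@H](/C=C/c2ccccc2)O[B-](C3CCCCC3)(C4CCCCC4)O1 | intermediate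
7 | (1E,3R,5S,6R)-6-chloro-1-phenylundec-1-ene-3,5-diol | CCCCC[C@@H](Cl)[C@@H](O)C[C@@H](O)/C=C/c1ccccc1 | intermediate
8 | (2S,3S,5R)-2-pentyl-5-[(E)-2-phenylethenyl]oxolan-3-ol | c1ccccc1/C=C/[C@H]2C[C@H](O)[C@H](CCCCC)O2 | intermediate
9 | tetradecanoyl chloride | CCCCCCCCCCCCCC(=O)Cl | starting material
10 | (2S,3S,5R)-2-pentyl-5-[(E)-2-phenylethenyl]oxolan-3-yl tetradecanoate | c1ccccc1/C=C/[C@H]2C[C@H](OC(=O)CCCCCCCCCCCCC)[C@H](CCCCC)O2 | intermediate
11 | 5-[(2R,4S,5S)-5-pentyl-4-(tetradecanoyloxy)oxolan-2-yl]-3-phenyl-1,2,4-trioxolane (mixture at the trioxolane carbons) | c1ccccc1C2OOC(O2)[C@H]3C[C@H](OC(=O)CCCCCCCCCCCCC)[C@H](CCCCC)O3 | intermediate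
12 | (2S,3S,5R)-5-formyl-2-pentyloxolan-3-yl tetradecanoate | O=C[C@H]1C[C@H](OC(=O)CCCCCCCCCCCCC)[C@H](CCCCC)O1 | intermediate
13 | 9-bromonon-1-ene | C=CCCCCCCCBr | starting material
14 | non-8-en-1-ylmagnesium bromide | C=CCCCCCCC[Mg]Br | intermediate
15 | bromomagnesium (1R)-1-[(2R,4S,5S)-5-pentyl-4-(tetradecanoyloxy)oxolan-2-yl]dec-9-en-1-olate | C=CCCCCCCC[C@@H](O[Mg]Br)[C@H]1C[C@H](OC(=O)CCCCCCCCCCCCC)[C@H](CCCCC)O1 | intermediate
16 | (2S,3S,5R)-5-[(1R)-1-hydroxydec-9-en-1-yl]-2-pentyloxolan-3-yl tetradecanoate | C=CCCCCCCC[C@@H](O)[C@H]1C[C@H](OC(=O)CCCCCCCCCCCCC)[C@H](CCCCC)O1 | target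

**Step count and risks**

Total steps: 6. Longest linear sequence: 6 (1 → 2 → 7 → 8 → 10 → 12 → 16).

The three steps most likely to fail:

Step 2 (the new tandem aldol/reduction). The risks are lower Cornforth selectivity with a boron enolate than with a lithium enolate, epimerisation of 2 by amine, and some 1,4-reduction of the enone. The fallback uses known chemistry, sets out from 2 and 3 and comes back at 7. Ketone 3 is deprotonated with LDA (THF, –78 °C) to lithium (3E)-4-phenylbuta-1,3-dien-2-olate F1. F1 adds to 2 and, after NH4Cl quench, gives the anti-chlorohydrin ketol (1E,5S,6R)-6-chloro-5-hydroxy-1-phenylundec-1-en-3-one F2. F2 is then reduced with Et2BOMe/NaBH4 (THF–MeOH, –78 °C, Narasaka–Prasad) to 7. This costs one extra step.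

Step 3 (ring closure next to a cinnamyl carbinol). The risk is that silver or adventitious acid ionises or eliminates the allylic, benzylic-conjugated C9–OH instead of letting it act as the nucleophile. The fallback carries C10 as a dimethyl acetal instead of a styryl group, so the closure can be run thermally without silver; it sets out from 2 and comes back at 12. 1,1-Dimethoxypropan-2-one (commercial, CC(=O)C(OC)OC) is enolised with LDA to lithium 3,3-dimethoxyprop-1-en-2-olate F3. F3 adds to 2 to give (4S,5R)-5-chloro-4-hydroxy-1,1-dimethoxydecan-2-one F4. Et2BOMe/NaBH4 gives the syn diol (2R,4S,5R)-5-chloro-1,1-dimethoxydecane-2,4-diol F5. Heating in MeOH (sealed tube, about 110 °C) closes the ring by SN2 to (2S,3S,5R)-5-(dimethoxymethyl)-2-pentyloxolan-3-ol F6. Acylation with 9 (pyridine, DMAP) gives (2S,3S,5R)-5-(dimethoxymethyl)-2-pentyloxolan-3-yl tetradecanoate F7. Aqueous TFA in CH2Cl2 (0 °C) hydrolyses the acetal to 12.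

Step 6 (substrate-controlled Grignard addition). The risks are only modest threo:erythro selectivity and some attack on the ester. The fallback replaces chelation control by catalyst control; it sets out from 12 and 14 and comes back at 16. Two equivalents of 14 are transmetallated with ZnCl2 (Et2O/1,4-dioxane, magnesium salts filtered off) to bis(non-8-en-1-yl)zinc F8. F8 is added to 12 with Ti(OiPr)4 and catalytic (1S,2S)-N,N'-bis(trifluoromethanesulfonyl)cyclohexane-1,2-diamine (toluene, –20 °C). This is the ligand enantiomer that gives (R)-carbinols from aldehydes and simple dialkylzincs, and the dialkylzinc leaves the ester untouched.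

**Further compounds**

F1 | step 2 | lithium (3E)-4-phenylbuta-1,3-dien-2-olate | [Li+].[O-]C(=C)/C=C/c1ccccc1
F2 | step 2 | (1E,5S,6R)-6-chloro-5-hydroxy-1-phenylundec-1-en-3-one | CCCCC[C@@H](Cl)[C@@H](O)CC(=O)/C=C/c1ccccc1
F3 | step 3 | lithium 3,3-dimethoxyprop-1-en-2-olate | [Li+].[O-]C(=C)C(OC)OC
F4 | step 3 | (4S,5R)-5-chloro-4-hydroxy-1,1-dimethoxydecan-2-one | CCCCC[C@@H](Cl)[C@@H](O)CC(=O)C(OC)OC
F5 | step 3 | (2R,4S,5R)-5-chloro-1,1-dimethoxydecane-2,4-diol | CCCCC[C@@H](Cl)[C@@H](O)C[C@@H](O)C(OC)OC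
F6 | step 3 | (2S,3S,5R)-5-(dimethoxymethyl)-2-pentyloxolan-3-ol | COC(OC)[C@H]1C[C@H](O)[C@H](CCCCC)O1
F7 | step 3 | (2S,3S,5R)-5-(dimethoxymethyl)-2-pentyloxolan-3-yl tetradecanoate | COC(OC)[C@H]1C[C@H](OC(=O)CCCCCCCCCCCCC)[C@H](CCCCC)O1
F8 | step 6 | bis(non-8-en-1-yl)zinc | C=CCCCCCCC[Zn]CCCCCCCC=C
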